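## Structural features

- The target contains two identical 7,8-dimethoxy-1-methylquinolin-2(1H)-one units, called unit X and unit Y here, flanking a cis-fused bis-dihydropyran core. Ring C is O-4(X), C-4(X), C-3(X), C-a, C-b, C-c. Ring D is O-4(Y), C-4(Y), C-3(Y), C-c, C-b, C-d, where C-d carries two methyl groups. The rings share the C-b–C-c bond.
- Three contiguous stereocentres sit on this core. C-a (S) carries H, C-3(X) and the CH2C(CH3)2OH chain. C-b (S) is the ring-fusion carbon bonded to C-d. C-c (R) is the ring-fusion carbon bonded to O-4(X) and C-3(Y). H-a/H-b are trans, H-b/H-c are cis, and the C-a side chain is anti to C-d.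
- C-c is the fragile point. It is an ether carbon whose leaving group is a vinylogous carboxylate (O-4 of unit X) and whose cation is stabilised by the 4-alkoxyquinolinone of unit Y, so acid can ionise and epimerise it. The tertiary alcohol and the tertiary ether at C-d are also acid-sensitive.
- The ten carbons between C-3(X) and C-3(Y) are two C5 units. No stereocentre carries a handle for an auxiliary, and the two halves are almost identical.
- The real difficulty is to join two near-identical halves while setting three contiguous stereocentres in the absolute sense. An intermolecular union leaves exo/endo, E/Z and facial selectivity without any constraint.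
- The key step exploits two features. First, the CH2C(CH3)2OH group on C-a is the hydrate of a 2-methylprop-1-enyl group, and C-b=C-d is the same unit. At the alkene oxidation level C-a therefore carries two identical isobutenyl groups and is not stereogenic; the unit C-a(CH=C(CH3)2)2 is the reduced skeleton of phorone. Second, C-c is at the aldehyde oxidation level (bonded to O and to the nucleophilic C-3 of unit Y). All three stereocentres can therefore be created together by a cycloaddition that selects one of two enantiotopic isobutenyl groups.

## Logic of the disconnections

**13 to 12.** The tertiary C–OH bond of the side chain is cut (hydration of a trisubstituted alkene in the forward sense). At the alkene level the C-a substituent becomes identical with the group that provides C-b and C-d, which removes the C-a stereocentre from every earlier precursor. The forward step must be a Markovnikov hydration of the only alkene under non-acidic conditions, because C-c does not tolerate strong acid.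

**12 to 8 and 10 (through 11).** Three bonds are cut: C-c–C-b and O-4(Y)–C-d (the two bonds of an oxa-[4+2] cycloaddition) and C-c–O-4(X) (a condensation). In one sentence: an enantioselective intramolecular oxa-[4+2] cycloaddition of the aryloxy-substituted quinolinedione methide 11, formed in the flask from 8 and 10, onto one of two enantiotopic isobutenyl groups. The cut is made here because C-c is an aldehyde carbon in disguise and because ring C can act as the tether that turns an intermolecular problem into an intramolecular one. Rings C and D and all three stereocentres disappear, leaving two achiral quinolinones of the same series. The forward step needs O-selective condensation, closure through O-4 of unit Y, cis ring fusion, H-a/H-b trans, and catalyst control of which isobutenyl group reacts.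

**8 to 5 and 7.** The C-3(X)–C-a bond is cut. C-3 of 5 is its nucleophilic carbon and 7 is a symmetrical pentadienyl electrophile, so one bond gives the whole achiral left half. The forward step must attack the central carbon of the dienyl unit, at carbon and not oxygen, and without acid that would cyclise O-4 onto an isobutenyl group.

**7 to 6.** The carbinol C–H bond is cut (1,2-reduction of a cross-conjugated dienone). The demand is 1,2- over 1,4-selectivity.

**10 to 5 (through 9).** The C-3(Y)–CHO bond is cut. The same quinolinone 5 serves both halves; the demand is mono-formylation at C-3.

**5 to 2 and 3 (through 4).** The amide N–C-2 bond and the C-4–C-4a bond are cut, which reveals a malonyl C3 unit and an N-methylaniline. The forward Friedel–Crafts closure has only one free ortho position, which is para to a methoxy group.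

**2 to 1.** The N–CH3 bond is cut; the demand is mono-methylation.

## Other disconnections considered

Alternative 1: The first that comes to mind cuts C-a–C-b and C-c–O-4(X), that is ring C.
- Forward key step: an intermolecular inverse-demand oxa-Diels–Alder reaction between the pyran C=C of the monomeric pyranoquinolinone A1 and the quinone methide A2 (from 5 and 3-hydroxy-3-methylbutanal).
- This is the shortest plan, by about two steps.
- Its weakness is that the dienophile is a hindered, weakly nucleophilic 1,2-disubstituted alkene, and A2 has easier outlets, such as addition of a second molecule of 5.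
- The configuration of C-a relative to the ring fusion would depend on both the E/Z geometry of A2 and exo/endo approach, with no tether to constrain either.
- Absolute control would require a catalyst to discriminate the faces of two unconnected partners.
- The chosen plan forms the other pair of bonds within a six-membered tether, where allylic strain and ring strain decide the relative configuration.

Alternative 2: Cut C-c–C-3(Y) and O-4(Y)–C-d, that is ring D, by a formal [3+3] annulation.
- Forward key step: the ring C lactol A3 (C-a and C-b set beforehand by an amine-catalysed conjugate addition/hemiacetalisation) is treated with 5 and acid. C-3 of 5 attacks the cyclic oxocarbenium ion at C-c, and O-4 then adds to the protonated isopropenyl group.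
- A nucleophile should approach the oxocarbenium ion anti to the C-b substituent, which gives the trans relationship; the cis fusion would depend on later equilibration.
- Making A3 needs an easily isomerised β,γ-unsaturated aldehyde or an α-branched enal.
- The stereocentres are set in three separate events over more steps.

Alternative 3: Cut only the two C–O bonds O-4(Y)–C-d and O-4(X)–C-c.
- Forward key step: an acid-triggered double cycloetherification of the bis(hydroxyquinolinonyl) diene A4, in which O-4(Y) captures the allyl cation and O-4(X) then adds to C-c.
- The key step forms no carbon–carbon bond, so the whole C10 chain, both aryl–carbon bonds and the C-a stereocentre must be built first.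
- C-a in A4 carries two carbon substituents that differ only by hydration state, which is hard to make enantioselectively.
- C-b would be set by a protonation with no kinetic bias.
- The tertiary alcohol competes with the enols for the cation.

Key step: step 6

Assumption: the sense of induction of the chiral phosphoramide in step 6 cannot be derived from first principles. The catalyst enantiomer used is the one that gives the configurations drawn.

## Route

Step 1
Reactants: 1 2,3-dimethoxyaniline
Product: 2 2,3-dimethoxy-N-methylaniline
Conditions: (CH2O)n, NaOMe, MeOH, reflux; then NaBH4, reflux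
Reagents that add atoms: paraformaldehyde (as formaldehyde), C=O
Why: Reductive mono-N-methylation: the aniline is converted into its N-methoxymethyl/imine adduct, which NaBH4 reduces, and the secondary amine does not condense again under these conditions.

Step 2
Reactants: 2 2,3-dimethoxy-N-methylaniline; 3 Meldrum's acid (2,2-dimethyl-1,3-dioxane-4,6-dione)
Product: 5 4-hydroxy-7,8-dimethoxy-1-methylquinolin-2(1H)-one, via malonamic acid 4 (not isolated)
Conditions: PhMe, 100 °C; evaporate; P2O5/MeSO3H (Eaton's reagent), 70 °C
Reagents that add atoms: none
Why: N-acylation by Meldrum's acid with loss of acetone should give the malonamic acid, and intramolecular Friedel–Crafts acylation followed by enolisation gives the 4-hydroxyquinolinone. Only one ortho position is free and it is para to a methoxy group, so the regiochemistry is fixed.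

Step 3
Reactants: 6 phorone (2,6-dimethylhepta-2,5-dien-4-one)
Product: 7 2,6-dimethylhepta-2,5-dien-4-ol
Conditions: NaBH4, CeCl3·7H2O, MeOH, 0 °C
Reagents that add atoms: none
Why: Luche reduction gives clean 1,2-reduction of the cross-conjugated dienone; the alcohol is kept cold and free of acid because it ionises readily.

Step 4
Reactants: 5 4-hydroxy-7,8-dimethoxy-1-methylquinolin-2(1H)-one; 7 2,6-dimethylhepta-2,5-dien-4-ol
Product: 8 3-(2,6-dimethylhepta-2,5-dien-4-yl)-4-hydroxy-7,8-dimethoxy-1-methylquinolin-2(1H)-one
Conditions: Pd(PPh3)4 (5 mol%), 4 Å MS, THF, 50 °C
Reagents that add atoms: none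
Why: Tsuji–Trost allylation with a free allylic alcohol, activated by the acidic enol of 5: the soft C-3 nucleophile should attack the less substituted CH terminus of the alkenyl π-allylpalladium intermediate, and any O-allyl ether would re-ionise under the zerovalent palladium catalyst, so C-allylation is the thermodynamic outcome. The neutral conditions avoid acid-induced cyclisation of O-4 onto an isobutenyl group; the product is achiral.

Step 5
Reactants: 5 4-hydroxy-7,8-dimethoxy-1-methylquinolin-2(1H)-one
Product: 10 4-hydroxy-7,8-dimethoxy-1-methyl-2-oxo-1,2-dihydroquinoline-3-carbaldehyde, via enaminone 9 (not isolated)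
Conditions: Me2NCH(OMe)2, PhMe, 80 °C; then 1 M aq NaOH, THF, rt; then aq HCl to pH 2
Reagents that add atoms: N,N-dimethylformamide dimethyl acetal, COC(OC)N(C)C; water, O
Why: Aminomethylenation of the active C-3 position followed by hydrolysis of the push–pull enaminone is a standard formylation of cyclic 1,3-dicarbonyl compounds; the second C-3 substituent cannot be introduced, so mono-formylation is assured.

Step 6
Reactants: 8 3-(2,6-dimethylhepta-2,5-dien-4-yl)-4-hydroxy-7,8-dimethoxy-1-methylquinolin-2(1H)-one; 10 4-hydroxy-7,8-dimethoxy-1-methyl-2-oxo-1,2-dihydroquinoline-3-carbaldehyde
Product: 12 (aS,bS,cR)-cis-fused hexacycle carrying 2-methylprop-1-enyl at C-a, via aryloxymethylidene dione 11 (not isolated)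
Conditions: N-triflylphosphoramide of 3,3'-bis(2,4,6-triisopropylphenyl)-1,1'-bi-2-naphthol (10 mol%; single enantiomer, chosen for the (aS,bS,cR) product), 5 Å MS, PhMe, 40 °C
Reagents that add atoms: none
Why: Proposed new method: acid-catalysed condensation of the enol hydroxyl of 8 with the vinylogous-acid aldehyde 10 (both C-3 positions are blocked, so only O–C bond formation is productive) should give the aryloxymethylidene dione 11, an electron-poor 1-oxadiene (the quinone methide of unit Y), which is trapped by one isobutenyl group in an asynchronous inverse-demand oxa-[4+2] cycloaddition, C-c–C-b first and O-4(Y)–C-d second at the incipient tertiary cation. The closest known reaction type is the acid-catalysed union of salicylaldehydes with alkenols through alkoxy ortho-quinone methides and their intramolecular [4+2] cycloaddition, including its chiral Brønsted acid version, together with the domino Knoevenagel/hetero-Diels–Alder reaction of 4-hydroxyquinolinones; what is new is an enol as the oxygen partner and a quinolinedione as the heterodiene. Ring D is closed by the cycloaddition itself (O-4(Y)–C-d and C-c–C-b), and ring C is the six-membered tether ring closed by the C-c–C-b bond, a 6-endo attack of the alkene on the oxocarbenium-like C-c in the stepwise limit. C-a versus C-b: allylic 1,3-strain with the cis methyl of the reacting trisubstituted alkene holds H-a in the alkene plane, so the methide adds to the face syn to C-3(X) and anti to the spectator isobutenyl group, which gives H-a/H-b trans. C-b versus C-c: the endo-E-syn transition state usual for tethers containing two sp2 atoms gives the cis fusion; the trans-fused isomer would push the C-a substituent and O-4(X) towards the planes of the neighbouring C-2 carbonyl groups, and because the C-c–O bond can ionise reversibly under the acid the cis isomer should also be the thermodynamic sink. Absolute configuration: the two isobutenyl groups are enantiotopic and each can reach only one face of C-c, so face selection at the methide within the ion pair or hydrogen-bonded complex with the chiral phosphoramide fixes all three centres at once. Regioselectivity: closure must occur through the ketone oxygen O-4(Y) and not the amide oxygen, which is favoured by the higher nucleophilicity of O-4 and is self-correcting, since the alternative tertiary imidate ether would re-ionise under the acid.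

Step 7
Reactants: 12 (aS,bS,cR)-cis-fused hexacycle carrying 2-methylprop-1-enyl at C-a
Product: 13 target: (aS,bS,cR)-cis-fused hexacycle carrying 2-hydroxy-2-methylpropyl at C-a
Conditions: Co(acac)2 (20 mol%), PhSiH3, O2 (1 atm), THF, rt; then PPh3
Reagents that add atoms: dioxygen, O=O
Why: Mukaiyama hydration: hydrogen-atom transfer from a cobalt hydride to the CH carbon of the only alkene gives the tertiary radical, which is captured by O2, and the peroxide is reduced to the tertiary alcohol. The conditions are neutral, so C-c is not ionised, and no stereocentre is formed or touched.

## Compound list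

1 | 2,3-dimethoxyaniline | Nc1cccc(OC)c1OC | starting material
2 | 2,3-dimethoxy-N-methylaniline | CNc1cccc(OC)c1OC | intermediate
3 | Meldrum's acid (2,2-dimethyl-1,3-dioxane-4,6-dione) | CC1(C)OC(=O)CC(=O)O1 | starting material
4 | 3-[(2,3-dimethoxyphenyl)(methyl)amino]-3-oxopropanoic acid (malonamic acid) | COc1cccc(N(C)C(=O)CC(=O)O)c1OC | intermediate (not isolated)
5 | 4-hydroxy-7,8-dimethoxy-1-methylquinolin-2(1H)-one | COc1ccc2c(O)cc(=O)n(C)c2c1OC | intermediate
6 | phorone (2,6-dimethylhepta-2,5-dien-4-one) | CC(C)=CC(=O)C=C(C)C | starting material
7 | 2,6-dimethylhepta-2,5-dien-4-ol | CC(C)=CC(O)C=C(C)C | intermediate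
8 | 3-(2,6-dimethylhepta-2,5-dien-4-yl)-4-hydroxy-7,8-dimethoxy-1-methylquinolin-2(1H)-one | COc1ccc2c(O)c(C(C=C(C)C)C=C(C)C)c(=O)n(C)c2c1OC | intermediate
9 | 3-[(dimethylamino)methylidene]-7,8-dimethoxy-1-methylquinoline-2,4(1H,3H)-dione (enaminone) | CN(C)C=C1C(=O)c2ccc(OC)c(OC)c2N(C)C1=O | intermediate (not isolated)
10 | 4-hydroxy-7,8-dimethoxy-1-methyl-2-oxo-1,2-dihydroquinoline-3-carbaldehyde | COc1ccc2c(O)c(C=O)c(=O)n(C)c2c1OC | intermediate
11 | 3-{[3-(2,6-dimethylhepta-2,5-dien-4-yl)-7,8-dimethoxy-1-methyl-2-oxo-1,2-dihydroquinolin-4-yl]oxymethylidene}-7,8-dimethoxy-1-methylquinoline-2,4(1H,3H)-dione, aryloxy group trans to the C-4 ketone | COc1ccc2c(O/C=C3/C(=O)c4ccc(OC)c(OC)c4N(C)C3=O)c(C(C=C(C)C)C=C(C)C)c(=O)n(C)c2c1OC | intermediate (not isolated)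
12 | (aS,bS,cR)-hexacycle: units X and Y fused through cis-fused rings C and D, gem-dimethyl at C-d, 2-methylprop-1-enyl at C-a | COc1ccc2c3c(c(=O)n(C)c2c1OC)[C@@H](C=C(C)C)[C@H]1[C@@H](O3)c2c(c3ccc(OC)c(OC)c3n(C)c2=O)OC1(C)C | intermediate
13 | (aS,bS,cR)-hexacycle: as 12 but with 2-hydroxy-2-methylpropyl at C-a (CNP0160874.2) | COc1ccc2c3c(c(=O)n(C)c2c1OC)[C@@H](CC(C)(C)O)[C@H]1[C@@H](O3)c2c(c3ccc(OC)c(OC)c3n(C)c2=O)OC1(C)C | target

## Step count and least certain steps

Total step count: 7. Longest linear sequence: 5 steps (steps 1, 2, 4, 6, 7; the branch through step 5 is equally long).

**Step 6 (key step, proposed new method).** Several processes could fail: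
- the uphill O-condensation of two vinylogous acids may not supply enough of 11;
- acid-catalysed addition of O-4 of 8 to its own isobutenyl group may compete;
- closure may occur through the amide oxygen;
- facial selectivity at the methide may be poor, which would erode the enantiomeric purity;
- some of the material may pass through the exo transition state and give the trans fusion.

Fallback by known chemistry, setting out from 5: condensation with 3-methylbut-2-enal (pyridine, 110 °C; Knoevenagel condensation and oxa-6π electrocyclisation) gives the pyranoquinolinone veprisine F1. Heating F1 (o-dichlorobenzene, 180 °C) opens it reversibly to the oxatriene F2, which adds as a 1-oxadiene across the pyran double bond of a second molecule of F1. This is the biomimetic inverse-demand oxa-Diels–Alder mode. The adduct with the relative configuration of 12 is separated from other dimers and resolved on a chiral stationary phase; the unwanted enantiomer F3 is discarded. The fallback returns to the route at 12.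

**Step 4.** The ionised dienyl unit may lose a proton to give a triene, be attacked at a tertiary terminus, or the skipped diene may migrate into conjugation.

Fallback, setting out from 2, builds the quinolinone ring last. Knoevenagel condensation of diethyl malonate with 3-methylbut-2-enal gives the alkylidene malonate F4. Copper-catalysed (CuBr·SMe2) 1,4-addition of 2-methylprop-1-enylmagnesium bromide gives the dienyl malonate F5. Thermal condensation of F5 with 2 in diphenyl ether at 250 °C, the classical route to 3-substituted 4-hydroxyquinolin-2-ones, returns to the route at 8.

**Step 7.** The tertiary radical may be reduced to the alkane instead of being oxygenated, or hydrogen abstraction may occur at C-a.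

Fallback, setting out from 12: oxymercuration with Hg(OAc)2 (divalent mercury) in THF/water gives the β-hydroxy organomercurial F6, which is demercurated with NaBH4/NaOH. This ionic Markovnikov hydration returns to the route at 13.

**Step 5.** Retro-Claisen loss of the formyl group during basic hydrolysis, or O-methylation of the enol by the acetal, may occur.

Fallback, setting out from 5: heating with triethyl orthoformate in acetic anhydride gives the ethoxymethylidene dione F7, which is hydrolysed with dilute aqueous acid and returns to the route at 10. F7 could also be tried directly in step 6 in place of 10.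

## Further compounds

F1 | step 6 | 7,8-dimethoxy-2,2,6-trimethyl-2,6-dihydro-5H-pyrano[3,2-c]quinolin-5-one (veprisine) | COc1ccc2c3c(c(=O)n(C)c2c1OC)C=CC(C)(C)O3
F2 | step 6 | 7,8-dimethoxy-1-methyl-3-(3-methylbut-2-en-1-ylidene)quinoline-2,4(1H,3H)-dione (oxatriene) | COc1ccc2c(c1OC)N(C)C(=O)C(=CC=C(C)C)C2=O
F3 | step 6 | (aR,bR,cS)-enantiomer of 12 | COc1ccc2c3c(c(=O)n(C)c2c1OC)[C@H](C=C(C)C)[C@@H]1[C@H](O3)c2c(c3ccc(OC)c(OC)c3n(C)c2=O)OC1(C)C
F4 | step 4 | diethyl 2-(3-methylbut-2-en-1-ylidene)malonate | CCOC(=O)C(=CC=C(C)C)C(=O)OCC
F5 | step 4 | diethyl 2-(2,6-dimethylhepta-2,5-dien-4-yl)malonate | CCOC(=O)C(C(C=C(C)C)C=C(C)C)C(=O)OCC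
F6 | step 7 | (aS,bS,cR)-hexacycle with 1-(acetoxymercurio)-2-hydroxy-2-methylpropyl at C-a | COc1ccc2c3c(c(=O)n(C)c2c1OC)[C@@H](C([Hg]OC(C)=O)C(C)(C)O)[C@H]1[C@@H](O3)c2c(c3ccc(OC)c(OC)c3n(C)c2=O)OC1(C)C
F7 | step 5 | 3-(ethoxymethylidene)-7,8-dimethoxy-1-methylquinoline-2,4(1H,3H)-dione | CCOC=C1C(=O)c2ccc(OC)c(OC)c2N(C)C1=O
A1 | alternative 1 | 7,8-dimethoxy-2,2,6-trimethyl-2,6-dihydro-5H-pyrano[3,2-c]quinolin-5-one (veprisine) | COc1ccc2c3c(c(=O)n(C)c2c1OC)C=CC(C)(C)O3
A2 | alternative 1 | 3-(3-hydroxy-3-methylbutylidene)-7,8-dimethoxy-1-methylquinoline-2,4(1H,3H)-dione | COc1ccc2c(c1OC)N(C)C(=O)C(=CCC(C)(C)O)C2=O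
A3 | alternative 2 | ring C lactol: (3R,4S)-2-hydroxy-4-(2-hydroxy-2-methylpropyl)-7,8-dimethoxy-6-methyl-3-(prop-1-en-2-yl)-3,4-dihydro-2H-pyrano[3,2-c]quinolin-5(6H)-one | COc1ccc2c3c(c(=O)n(C)c2c1OC)[C@@H](CC(C)(C)O)[C@H](C(C)=C)C(O)O3
A4 | alternative 3 | bis(4-hydroxy-7,8-dimethoxy-1-methyl-2-oxoquinolin-3-yl) diene with the C-a stereocentre, 2-hydroxy-2-methylpropyl at C-a and isopropenyl at C-b | COc1ccc2c(O)c(c(=O)n(C)c2c1OC)[C@@H](CC(C)(C)O)C(=Cc1c(O)c2ccc(OC)c(OC)c2n(C)c1=O)C(C)=C
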